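**Plan**

- Numbering: the target chain is C1–C24, C1 being the CH2 of the isopropenyl group next to the 3R centre; the oxiranes are C10–C11 and C14–C15. The target is (3R,7R,10S,11S,14S,15S,18R,22S).
- Cuts: C4–C5 and C20–C21 (alkyl–allyl couplings with the two enantiomeric 2,3-dimethylbut-3-enyl units), then C7–CH3 and C18–CH3 (twofold SN2′ methylation), then C6–C7/C18–C19 (Baylis–Hillman), C8–C9/C16–C17 (triflate displacement) and C10=C11/C14=C15 (Wittig), back to succinaldehyde (C11–C14).
- Forward: the chain grows in both directions from C11–C14. The only rings, the two oxiranes, arise together in step 3. The C2 symmetry is kept up to the C5–C20 diol and broken only for the last couplings (C4–C5 first, C20–C21 last).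
- Enabling feature: C7 and C18 are homotopic CH(CH3) carbons, each next to a methylidene-bearing carbon (C6, C19). This is the imprint of C-methylation of a C6=C7 (C18=C19) alkene with allylic shift. The C10–C11 and C14–C15 oxirane rings are spectators.
- Stereochemistry: C10, C11, C14, C15 from L-(+)-diethyl tartrate (Sharpless epoxidation); C7 and C18 from the chiral copper catalyst of the key step; C3 and C22 from the (R)- and (S)-Roche esters.

Key step: step 9

Remark: the facial sense of the copper–Taniaphos catalyst on (Z)-2-(bromomethyl)alk-2-enoates is assumed to give 7R,18R with the (R,R)-ligand. It is to be confirmed on a simple model substrate, and the (S,S)-ligand is used in step 9 if the sense is opposite, nothing else changing.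

**Route**

Step 1
Reactants: 1 2,5-dimethoxytetrahydrofuran; 2 ethyl 2-(triphenyl-λ5-phosphanylidene)propanoate (two equivalents enter the product)
Product: 4 diethyl (2E,6E)-2,7-dimethylocta-2,6-dienedioate, via succinaldehyde 3 (not isolated)
Conditions: 0.1 M aq. HCl, 70 °C; NaHCO3 to pH 7; then 2 (2.3 equiv), CH2Cl2, rt
Reagents that add atoms: ethyl 2-(triphenyl-λ5-phosphanylidene)propanoate (second equivalent of 2), CCOC(=O)C(C)=P(c1ccccc1)(c1ccccc1)c1ccccc1; water, O (its oxygen reaches only intermediate 3)
Why: Acid hydrolysis of the bis-acetal frees succinaldehyde, which is trapped at once in a twofold Wittig reaction with the stabilised α-methyl ylide, a reagent class that gives (E)-2-methylenoates and so fixes the C10=C11 and C14=C15 geometry.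

Step 2
Reactants: 4 diethyl (2E,6E)-2,7-dimethylocta-2,6-dienedioate
Product: 5 (2E,6E)-2,7-dimethylocta-2,6-diene-1,8-diol
Conditions: iBu2AlH (4.5 equiv), CH2Cl2, −78 → 0 °C; aq. KNaC4H4O6 (Rochelle salt)
Reagents that add atoms: none
Why: iBu2AlH reduction of α,β-unsaturated esters proceeds in 1,2-fashion to the allylic alcohols and leaves the trisubstituted alkenes alone.

Step 3
Reactants: 5 (2E,6E)-2,7-dimethylocta-2,6-diene-1,8-diol
Product: 6 (2S,3S,6S,7S)-2,3:6,7-diepoxy-2,7-dimethyloctane-1,8-diol
Conditions: Ti(OiPr)4, L-(+)-diethyl tartrate, tBuOOH (anhydrous, isooctane), 4 Å molecular sieves, CH2Cl2, −20 °C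
Reagents that add atoms: tert-butyl hydroperoxide, CC(C)(C)OO
Why: Twofold Sharpless asymmetric epoxidation with L-(+)-diethyl tartrate should epoxidise each (E)-2-methylallyl alcohol terminus on the face that gives the (2S,3S)-epoxy alcohol (C10, C11, C14, C15 of the target, all S), and since the two events are independent a wrong-face event ends in the meso diastereomer, to be removed here, and not in the enantiomer.

Step 4
Reactants: 6 (2S,3S,6S,7S)-2,3:6,7-diepoxy-2,7-dimethyloctane-1,8-diol
Product: 7 bis(trifluoromethanesulfonate) of 6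
Conditions: Tf2O (2.4 equiv), 2,6-lutidine (3 equiv), CH2Cl2, −78 °C; cold aqueous wash, used crude at once
Reagents that add atoms: trifluoromethanesulfonic anhydride, O=S(=O)(OS(=O)(=O)C(F)(F)F)C(F)(F)F
Why: O-Sulfonylation of the primary hydroxyls of 2,3-epoxy alcohols with Tf2O and a hindered pyridine base is fast at −78 °C, and the sensitive bis-triflate is carried on cold and unpurified.

Step 5
Reactants: 7 bis(trifluoromethanesulfonate) of 6; 8 allylmagnesium bromide (two equivalents enter the product)
Product: 9 (5S,6S,9S,10S)-5,6:9,10-diepoxy-5,10-dimethyltetradeca-1,13-diene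
Conditions: 8 (3 equiv), CuI (20 mol%), Et2O, −78 → −40 °C
Reagents that add atoms: allylmagnesium bromide (second equivalent of 8), C=CC[Mg]Br
Why: Copper-catalysed Grignard displacement of a primary triflate (SN2 at C9 and C16) should be far faster at −78 °C than opening of the neighbouring trisubstituted oxiranes, so C8–C9 and C16–C17 form and the four stereocentres stay untouched.

Step 6
Reactants: 9 (5S,6S,9S,10S)-5,6:9,10-diepoxy-5,10-dimethyltetradeca-1,13-diene
Product: 10 (4S,5S,8S,9S)-4,5:8,9-diepoxy-4,9-dimethyldodecanedial (C7–C18 dialdehyde)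
Conditions: O3, CH2Cl2, −78 °C; then PPh3, −78 °C → rt
Reagents that add atoms: ozone, [O-][O+]=O
Why: Ozonolysis with reductive work-up cleaves only the two vinyl groups, oxiranes being inert to ozone, and places the aldehyde carbons at C7 and C18.

Step 7
Reactants: 10 (4S,5S,8S,9S)-4,5:8,9-diepoxy-4,9-dimethyldodecanedial; 11 methyl acrylate (two equivalents enter the product)
Product: 12 dimethyl (6S,7S,10S,11S)-6,7:10,11-diepoxy-3,14-dihydroxy-6,11-dimethyl-2,15-dimethylidenehexadecanedioate (epimers at the two carbinol carbons, C7 and C18 of the target)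
Conditions: 11 (10 equiv), DABCO (1 equiv), MeOH (cat.), rt; chromatography on Et3N-deactivated silica
Reagents that add atoms: methyl acrylate (second equivalent of 11), C=CC(=O)OC
Why: Twofold Morita–Baylis–Hillman reaction of the unhindered aliphatic aldehydes forms C6–C7 and C18–C19; the new carbinol centres are uncontrolled, which is harmless because they become sp2 in step 8, and the basic medium should keep the γ,δ-epoxy alcohol from closing to a tetrahydrofuran.

Step 8
Reactants: 12 bis(Baylis–Hillman adduct)
Product: 13 dimethyl (2Z,6S,7S,10S,11S,14Z)-2,15-bis(bromomethyl)-6,7:10,11-diepoxy-6,11-dimethylhexadeca-2,14-dienedioate (C5–C20 bis-epoxy bis[(Z)-2-(bromomethyl)enoate])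
Conditions: NBS (2.6 equiv), Me2S (3 equiv), CH2Cl2, −20 → 0 °C
Reagents that add atoms: N-bromosuccinimide, O=C1CCC(=O)N1Br
Why: Corey–Kim-type activation of the allylic hydroxyls followed by SN2′ return of bromide is the standard acid-free route from Baylis–Hillman adducts to the thermodynamically preferred (Z)-2-(bromomethyl)alk-2-enoates, and oxiranes tolerate it.

Step 9
Reactants: 13 C5–C20 bis-epoxy bis[(Z)-2-(bromomethyl)enoate]; 14 methylmagnesium bromide (one equivalent is consumed at each terminus)
Product: 15 dimethyl (3R,6S,7S,10S,11S,14R)-6,7:10,11-diepoxy-3,6,11,14-tetramethyl-2,15-dimethylidenehexadecanedioate (C5–C20 bis-epoxy bis(α-methylene ester), 7R,18R)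
Conditions: CuBr·SMe2 (10 mol%), (R,R)-Taniaphos (12 mol%), CH2Cl2, −78 °C; 14 (2.4 equiv), added as Et2O solution over 2 h; MeOH quench at −78 °C
Reagents that add atoms: methylmagnesium bromide (second equivalent of 14), C[Mg]Br
Why: MeMgBr transmetalates to a phosphine-bound methylcopper (monovalent copper) that binds the C6=C7 alkene, adds oxidatively at C7 anti to the departing bromide to give an allyl complex of trivalent copper, and reductively eliminates to form C7–CH3 while the double bond moves to C6=CH2; a second molecule of MeMgBr does the same at C18/C19, so two methyl groups enter 15. The closest known reaction type is the copper-catalysed enantioselective SN2′ allylic alkylation of allyl bromides and of Baylis–Hillman-derived 2-(halomethyl)alk-2-enoates with Grignard reagents, here run twice on one substrate. No ring is closed and the two oxiranes are spectators. C7 and C18 are both set by the chiral ligand, which selects one face of each stereodefined (Z)-alkene; the two ends are homotopic and remote from the oxirane stereocentres, so they should react alike, and a wrong-face event ends in a diastereomer and not in the enantiomer. The step needs γ over α attack, which the electrophilic β-carbon of the enoate and the bidentate phosphine both favour, and it needs the esters, the oxiranes and the product acrylate to stay untouched, which −78 °C and slow addition of the Grignard reagent should secure.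

Step 10
Reactants: 15 C5–C20 bis-epoxy bis(α-methylene ester)
Product: 16 (3R,6S,7S,10S,11S,14R)-6,7:10,11-diepoxy-3,6,11,14-tetramethyl-2,15-dimethylidenehexadecane-1,16-diol (C5–C20 diol)
Conditions: iBu2AlH (5 equiv), CH2Cl2, −78 °C; aq. KNaC4H4O6 (Rochelle salt)
Reagents that add atoms: none
Why: iBu2AlH reduction of the 2-substituted acrylates in 1,2-fashion at −78 °C gives the 2-substituted allyl alcohols at C5 and C20 without touching the oxiranes or the C7/C18 centres.

Step 11
Reactants: 16 C5–C20 diol
Product: 17 mono(tert-butyldiphenylsilyl) ether of 16 (C5–OH free, C20–OSi)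
Conditions: tBuPh2SiCl (1.0 equiv), imidazole, CH2Cl2, −20 → 0 °C; recovered 16 recycled
Reagents that add atoms: tert-butyl(chloro)diphenylsilane, CC(C)(C)[Si](Cl)(c1ccccc1)c1ccccc1
Why: The two hydroxyls are homotopic, so silylation with one equivalent of silyl chloride gives a single monosilyl ether in statistical amount and breaks the C2 symmetry, the diphenylsilyl group being chosen to survive the Appel and coupling steps.

Step 12
Reactants: 17 mono(tert-butyldiphenylsilyl) ether of 16
Product: 18 C5 bromide of 17 (5-bromo-20-silyloxy compound, 7R,10S,11S,14S,15S,18R)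
Conditions: CBr4, PPh3, CH2Cl2, 0 °C
Reagents that add atoms: carbon tetrabromide, BrC(Br)(Br)Br
Why: The Appel reaction converts the free primary allylic alcohol into the bromide under neutral conditions that leave oxiranes and the silyl ether alone.

Step 13
Reactants: 19 methyl (R)-3-hydroxy-2-methylpropanoate
Product: 20 methyl (R)-3-[(tert-butyldimethylsilyl)oxy]-2-methylpropanoate
Conditions: tBuMe2SiCl, imidazole, CH2Cl2, 0 °C → rt
Reagents that add atoms: tert-butyl(chloro)dimethylsilane, CC(C)(C)[Si](C)(C)Cl
Why: Silylation of the primary hydroxyl protects it through the organometallic steps and does not touch the α-stereocentre.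

Step 14
Reactants: 20 methyl (R)-3-[(tert-butyldimethylsilyl)oxy]-2-methylpropanoate; 14 methylmagnesium bromide
Product: 22 (R)-4-[(tert-butyldimethylsilyl)oxy]-3-methylbutan-2-one, via Weinreb amide 21 (not isolated)
Conditions: MeNHOMe·HCl (1.5 equiv), iPrMgCl (3.0 equiv), THF, −20 °C; then 14 (3 equiv), −20 → 0 °C; aq. NH4Cl
Reagents that add atoms: N,O-dimethylhydroxylamine hydrochloride, CNOC.Cl (its atoms reach only intermediate 21)
Why: Weinreb ketone synthesis in one pot, the magnesium amide converting the ester into the N-methoxy-N-methylamide and MeMgBr then adding once because the chelated tetrahedral intermediate is stable, with low temperature protecting the α-stereocentre.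

Step 15
Reactants: 22 (R)-4-[(tert-butyldimethylsilyl)oxy]-3-methylbutan-2-one
Product: 23 (S)-tert-butyl[(2,3-dimethylbut-3-en-1-yl)oxy]dimethylsilane
Conditions: Cp2TiMe2 (2 equiv), toluene, 65 °C, dark
Reagents that add atoms: dimethyltitanocene Cp2TiMe2, C[Ti](C)(C1C=CC=C1)C1C=CC=C1
Why: Petasis methylenation with the neutral titanocene methylidene turns the enolisable α-branched ketone into the isopropenyl group without the base that could epimerise the stereocentre or eliminate the β-silyloxy group (the descriptor changes from R to S only through the priority rules).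

Step 16
Reactants: 23 (S)-tert-butyl[(2,3-dimethylbut-3-en-1-yl)oxy]dimethylsilane
Product: 24 (S)-2,3-dimethylbut-3-en-1-ol
Conditions: Bu4NF, THF, 0 °C → rt; careful distillation
Reagents that add atoms: none
Why: Fluoride-induced desilylation frees the volatile homoallylic alcohol without touching the stereocentre.

Step 17
Reactants: 24 (S)-2,3-dimethylbut-3-en-1-ol
Product: 26 (S)-4-bromo-2,3-dimethylbut-1-ene, via mesylate 25 (not isolated)
Conditions: MsCl, Et3N, THF, 0 °C; then LiBr (5 equiv), rt → 45 °C; distillation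
Reagents that add atoms: methanesulfonyl chloride, CS(=O)(=O)Cl (its atoms reach only intermediate 25); lithium bromide, [Li+].[Br-]
Why: Mesylation followed by SN2 displacement with bromide at the primary carbon gives the bromide without acid, so the 1,1-disubstituted alkene and the adjacent stereocentre stay intact.

Step 18
Reactants: 27 methyl (S)-3-hydroxy-2-methylpropanoate
Product: 28 methyl (S)-3-[(tert-butyldimethylsilyl)oxy]-2-methylpropanoate
Conditions: tBuMe2SiCl, imidazole, CH2Cl2, 0 °C → rt
Reagents that add atoms: tert-butyl(chloro)dimethylsilane, CC(C)(C)[Si](C)(C)Cl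
Why: Silylation as in step 13, in the enantiomeric series.

Step 19
Reactants: 28 methyl (S)-3-[(tert-butyldimethylsilyl)oxy]-2-methylpropanoate; 14 methylmagnesium bromide
Product: 30 (S)-4-[(tert-butyldimethylsilyl)oxy]-3-methylbutan-2-one, via Weinreb amide 29 (not isolated)
Conditions: MeNHOMe·HCl (1.5 equiv), iPrMgCl (3.0 equiv), THF, −20 °C; then 14 (3 equiv), −20 → 0 °C; aq. NH4Cl
Reagents that add atoms: N,O-dimethylhydroxylamine hydrochloride, CNOC.Cl (its atoms reach only intermediate 29)
Why: Weinreb ketone synthesis as in step 14, in the enantiomeric series.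

Step 20
Reactants: 30 (S)-4-[(tert-butyldimethylsilyl)oxy]-3-methylbutan-2-one
Product: 31 (R)-tert-butyl[(2,3-dimethylbut-3-en-1-yl)oxy]dimethylsilane
Conditions: Cp2TiMe2 (2 equiv), toluene, 65 °C, dark
Reagents that add atoms: dimethyltitanocene Cp2TiMe2, C[Ti](C)(C1C=CC=C1)C1C=CC=C1
Why: Petasis methylenation as in step 15, in the enantiomeric series.

Step 21
Reactants: 31 (R)-tert-butyl[(2,3-dimethylbut-3-en-1-yl)oxy]dimethylsilane
Product: 32 (R)-2,3-dimethylbut-3-en-1-ol
Conditions: Bu4NF, THF, 0 °C → rt; careful distillation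
Reagents that add atoms: none
Why: Fluoride-induced desilylation as in step 16.

Step 22
Reactants: 32 (R)-2,3-dimethylbut-3-en-1-ol
Product: 34 (R)-4-bromo-2,3-dimethylbut-1-ene, via mesylate 33 (not isolated)
Conditions: MsCl, Et3N, THF, 0 °C; then LiBr (5 equiv), rt → 45 °C; distillation
Reagents that add atoms: methanesulfonyl chloride, CS(=O)(=O)Cl (its atoms reach only intermediate 33); lithium bromide, [Li+].[Br-]
Why: Mesylation and SN2 bromide displacement as in step 17.

Step 23
Reactants: 18 C5 bromide (20-silyloxy); 26 (S)-4-bromo-2,3-dimethylbut-1-ene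
Product: 36 C1–C20 silyl ether (3R,7R,10S,11S,14S,15S,18R; C20–OSi), via Grignard reagent 35 (not isolated)
Conditions: 26 (2.5 equiv), Mg, THF, 25 °C; this solution added to 18 and Li2CuCl4 (5 mol%), THF, −78 → −20 °C
Reagents that add atoms: magnesium, [Mg] (its atom reaches only intermediate 35)
Why: Kochi-type copper-catalysed coupling of a primary alkyl Grignard reagent with an allylic bromide forms C4–C5; SN2 and SN2′ attack give the same product because the allyl unit carries its substituent on the central carbon, the homoallylic Grignard reagent is made and used without delay so that it keeps its constitution and configuration (C3 comes unchanged from 26), and at low temperature the oxiranes and the allyl silyl ether are left alone.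

Step 24
Reactants: 36 C1–C20 silyl ether
Product: 37 C1–C20 allylic alcohol (C20–OH)
Conditions: Bu4NF, THF, 0 °C → rt
Reagents that add atoms: none
Why: Fluoride-induced desilylation frees the C20 allylic alcohol without affecting oxiranes or alkenes.

Step 25
Reactants: 37 C1–C20 allylic alcohol
Product: 38 C1–C20 allylic bromide (C20–Br)
Conditions: CBr4, PPh3, CH2Cl2, 0 °C
Reagents that add atoms: carbon tetrabromide, BrC(Br)(Br)Br
Why: Appel reaction as in step 12.

Step 26
Reactants: 38 C1–C20 allylic bromide; 34 (R)-4-bromo-2,3-dimethylbut-1-ene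
Product: 40 target (3R,7R,10S,11S,14S,15S,18R,22S)-10,11:14,15-diepoxy-2,3,7,10,15,18,22,23-octamethyl-6,19-dimethylidenetetracosa-1,23-diene, via Grignard reagent 39 (not isolated)
Conditions: 34 (2.5 equiv), Mg, THF, 25 °C; this solution added to 38 and Li2CuCl4 (5 mol%), THF, −78 → −20 °C
Reagents that add atoms: magnesium, [Mg] (its atom reaches only intermediate 39)
Why: Second Kochi-type coupling, now with the (R)-Grignard reagent, forms C20–C21 and brings in C22 as S (the descriptor changes only through the priority rules), completing the C24 chain.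

**Compound list**

1 | 2,5-dimethoxytetrahydrofuran | COC1CCC(OC)O1 | starting material
2 | ethyl 2-(triphenyl-λ5-phosphanylidene)propanoate | CCOC(=O)C(C)=P(c1ccccc1)(c1ccccc1)c1ccccc1 | starting material
3 | succinaldehyde (formed in the flask) | O=CCCC=O | intermediate
4 | diethyl (2E,6E)-2,7-dimethylocta-2,6-dienedioate | CCOC(=O)/C(C)=C/CC/C=C(\C)C(=O)OCC | intermediate
5 | (2E,6E)-2,7-dimethylocta-2,6-diene-1,8-diol | OC/C(C)=C/CC/C=C(\C)CO | intermediate
6 | (2S,3S,6S,7S)-2,3:6,7-diepoxy-2,7-dimethyloctane-1,8-diol | OC[C@]1(C)O[C@H]1CC[C@@H]1O[C@@]1(C)CO | intermediate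
7 | (2S,3S,6S,7S)-2,3:6,7-diepoxy-2,7-dimethyloctane-1,8-diyl bis(trifluoromethanesulfonate) | FC(F)(F)S(=O)(=O)OC[C@]1(C)O[C@H]1CC[C@@H]1O[C@@]1(C)COS(=O)(=O)C(F)(F)F | intermediate
8 | allylmagnesium bromide | C=CC[Mg]Br | starting material
9 | (5S,6S,9S,10S)-5,6:9,10-diepoxy-5,10-dimethyltetradeca-1,13-diene | C=CCC[C@]1(C)O[C@H]1CC[C@@H]1O[C@@]1(C)CCC=C | intermediate
10 | (4S,5S,8S,9S)-4,5:8,9-diepoxy-4,9-dimethyldodecanedial | O=CCC[C@]1(C)O[C@H]1CC[C@@H]1O[C@@]1(C)CCC=O | intermediate
11 | methyl acrylate | C=CC(=O)OC | starting material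
12 | dimethyl (6S,7S,10S,11S)-6,7:10,11-diepoxy-3,14-dihydroxy-6,11-dimethyl-2,15-dimethylidenehexadecanedioate (epimers at C3 and C14) | COC(=O)C(=C)C(O)CC[C@]1(C)O[C@H]1CC[C@@H]1O[C@@]1(C)CCC(O)C(=C)C(=O)OC | intermediate
13 | dimethyl (2Z,6S,7S,10S,11S,14Z)-2,15-bis(bromomethyl)-6,7:10,11-diepoxy-6,11-dimethylhexadeca-2,14-dienedioate | COC(=O)/C(CBr)=C/CC[C@]1(C)O[C@H]1CC[C@@H]1O[C@@]1(C)CC/C=C(\CBr)C(=O)OC | intermediate
14 | methylmagnesium bromide | C[Mg]Br | starting material
15 | dimethyl (3R,6S,7S,10S,11S,14R)-6,7:10,11-diepoxy-3,6,11,14-tetramethyl-2,15-dimethylidenehexadecanedioate | COC(=O)C(=C)[C@H](C)CC[C@]1(C)O[C@H]1CC[C@@H]1O[C@@]1(C)CC[C@@H](C)C(=C)C(=O)OC | intermediate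
16 | (3R,6S,7S,10S,11S,14R)-6,7:10,11-diepoxy-3,6,11,14-tetramethyl-2,15-dimethylidenehexadecane-1,16-diol | OCC(=C)[C@H](C)CC[C@]1(C)O[C@H]1CC[C@@H]1O[C@@]1(C)CC[C@@H](C)C(=C)CO | intermediate
17 | (3R,6S,7S,10S,11S,14R)-16-[(tert-butyldiphenylsilyl)oxy]-6,7:10,11-diepoxy-3,6,11,14-tetramethyl-2,15-dimethylidenehexadecan-1-ol | OCC(=C)[C@H](C)CC[C@]1(C)O[C@H]1CC[C@@H]1O[C@@]1(C)CC[C@@H](C)C(=C)CO[Si](c1ccccc1)(c1ccccc1)C(C)(C)C | intermediate
18 | tert-butyl{[(3R,6S,7S,10S,11S,14R)-16-bromo-6,7:10,11-diepoxy-3,6,11,14-tetramethyl-2,15-dimethylidenehexadecyl]oxy}diphenylsilane (C5 bromide of 17) | BrCC(=C)[C@H](C)CC[C@]1(C)O[C@H]1CC[C@@H]1O[C@@]1(C)CC[C@@H](C)C(=C)CO[Si](c1ccccc1)(c1ccccc1)C(C)(C)C | intermediate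
19 | methyl (R)-3-hydroxy-2-methylpropanoate | COC(=O)[C@H](C)CO | starting material
20 | methyl (R)-3-[(tert-butyldimethylsilyl)oxy]-2-methylpropanoate | COC(=O)[C@H](C)CO[Si](C)(C)C(C)(C)C | intermediate
21 | (R)-3-[(tert-butyldimethylsilyl)oxy]-N-methoxy-N,2-dimethylpropanamide (formed in the flask) | CON(C)C(=O)[C@H](C)CO[Si](C)(C)C(C)(C)C | intermediate
22 | (R)-4-[(tert-butyldimethylsilyl)oxy]-3-methylbutan-2-one | CC(=O)[C@H](C)CO[Si](C)(C)C(C)(C)C | intermediate
23 | (S)-tert-butyl[(2,3-dimethylbut-3-en-1-yl)oxy]dimethylsilane | C=C(C)[C@H](C)CO[Si](C)(C)C(C)(C)C | intermediate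
24 | (S)-2,3-dimethylbut-3-en-1-ol | C=C(C)[C@H](C)CO | intermediate
25 | (S)-2,3-dimethylbut-3-en-1-yl methanesulfonate (formed in the flask) | C=C(C)[C@H](C)COS(C)(=O)=O | intermediate
26 | (S)-4-bromo-2,3-dimethylbut-1-ene | C=C(C)[C@H](C)CBr | intermediate
27 | methyl (S)-3-hydroxy-2-methylpropanoate | COC(=O)[C@@H](C)CO | starting material
28 | methyl (S)-3-[(tert-butyldimethylsilyl)oxy]-2-methylpropanoate | COC(=O)[C@@H](C)CO[Si](C)(C)C(C)(C)C | intermediate
29 | (S)-3-[(tert-butyldimethylsilyl)oxy]-N-methoxy-N,2-dimethylpropanamide (formed in the flask) | CON(C)C(=O)[C@@H](C)CO[Si](C)(C)C(C)(C)C | intermediate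
30 | (S)-4-[(tert-butyldimethylsilyl)oxy]-3-methylbutan-2-one | CC(=O)[C@@H](C)CO[Si](C)(C)C(C)(C)C | intermediate
31 | (R)-tert-butyl[(2,3-dimethylbut-3-en-1-yl)oxy]dimethylsilane | C=C(C)[C@@H](C)CO[Si](C)(C)C(C)(C)C | intermediate
32 | (R)-2,3-dimethylbut-3-en-1-ol | C=C(C)[C@@H](C)CO | intermediate
33 | (R)-2,3-dimethylbut-3-en-1-yl methanesulfonate (formed in the flask) | C=C(C)[C@@H](C)COS(C)(=O)=O | intermediate
34 | (R)-4-bromo-2,3-dimethylbut-1-ene | C=C(C)[C@@H](C)CBr | intermediate
35 | (S)-(2,3-dimethylbut-3-en-1-yl)magnesium bromide (formed in the flask) | C=C(C)[C@H](C)C[Mg]Br | intermediate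
36 | tert-butyldiphenylsilyl ether of 37 (C1–C20 silyl ether, 3R,7R,10S,11S,14S,15S,18R in target numbering, C20–OSi) | C=C(C)[C@H](C)CCC(=C)[C@H](C)CC[C@]1(C)O[C@H]1CC[C@@H]1O[C@@]1(C)CC[C@@H](C)C(=C)CO[Si](c1ccccc1)(c1ccccc1)C(C)(C)C | intermediate
37 | (3R,6S,7S,10S,11S,14R,18R)-6,7:10,11-diepoxy-3,6,11,14,18,19-hexamethyl-2,15-dimethylideneicos-19-en-1-ol (C1–C20 allylic alcohol) | C=C(C)[C@H](C)CCC(=C)[C@H](C)CC[C@]1(C)O[C@H]1CC[C@@H]1O[C@@]1(C)CC[C@@H](C)C(=C)CO | intermediate
38 | (3R,6S,7S,10S,11S,14R,18R)-1-bromo-6,7:10,11-diepoxy-3,6,11,14,18,19-hexamethyl-2,15-dimethylideneicos-19-ene (C1–C20 allylic bromide) | C=C(C)[C@H](C)CCC(=C)[C@H](C)CC[C@]1(C)O[C@H]1CC[C@@H]1O[C@@]1(C)CC[C@@H](C)C(=C)CBr | intermediate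
39 | (R)-(2,3-dimethylbut-3-en-1-yl)magnesium bromide (formed in the flask) | C=C(C)[C@@H](C)C[Mg]Br | intermediate
40 | (3R,7R,10S,11S,14S,15S,18R,22S)-10,11:14,15-diepoxy-2,3,7,10,15,18,22,23-octamethyl-6,19-dimethylidenetetracosa-1,23-diene | C=C(C)[C@H](C)CCC(=C)[C@H](C)CC[C@]1(C)O[C@H]1CC[C@@H]1O[C@@]1(C)CC[C@@H](C)C(=C)CC[C@H](C)C(=C)C | target

**Count and risks**

Total step count: 26. Longest linear sequence: 16 steps (steps 1–12 and 23–26, from 1).

Steps most likely to fail:

1. Step 9. Enantiofacial control may be incomplete at one or both termini, or a ligand-free background SN2′ methylation may compete, which would leave C7/C18 epimers that are hard to remove. The fallback sets out from dialdehyde 10 and comes back at diol 16. Wittig reaction of 10 with S-ethyl 2-(triphenylphosphoranylidene)ethanethioate should give the bis[(E)-enethioate] F1. Twofold copper-catalysed conjugate addition of MeMgBr (CuBr·SMe2, a Josiphos ligand of the enantiomer that gives 7R,18R, tBuOMe, −75 °C) then sets C7 and C18 in the bis(3-methyl thioester) F2. iBu2AlH at −78 °C reduces the thioesters to the 3-methyl dialdehyde F3, and α-methylenation with aqueous formaldehyde (pyrrolidine and propionic acid as catalysts) gives the bis(2-methylidene aldehyde) F4. NaBH4 with CeCl3·7H2O in MeOH finally reduces F4 in 1,2-fashion to 16.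

2. Step 5 (with step 4). The epoxy triflate may decompose, or the allyl nucleophile may open the oxirane instead of displacing the triflate at the carbon next to a fully substituted oxirane carbon. The fallback sets out from 1 and comes back at dialdehyde 10. Succinaldehyde 3, this time distilled, is treated with isopropenylmagnesium bromide to give the diene diol F5. A twofold Johnson–Claisen rearrangement (triethyl orthoacetate, cat. propionic acid, 140 °C) gives the (4E,8E)-diene diester F6. Shi epoxidation with the L-fructose-derived ketone (1,2:4,5-di-O-isopropylidene-β-L-erythro-2,3-hexodiulo-2,6-pyranose, the enantiomer needed for the all-S oxiranes), KHSO5 and K2CO3 gives the bis-epoxy diester F7, and iBu2AlH at −78 °C gives 10.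

3. Step 7. The twofold Baylis–Hillman addition may be slow and incomplete, with aldol self-condensation of the dialdehyde and 5-exo opening of the oxiranes by the new C7/C18 hydroxyls over the long reaction time. The fallback sets out from 10 and comes back at 12. The lithium enolate of methyl 3-(dimethylamino)propanoate (LiN(iPr)2, THF, −78 °C) should add to both aldehydes within minutes to give the bis(α-aminomethyl β-hydroxy ester) F8. N-Methylation with MeI gives the bis(trimethylammonium) diiodide F9, and NaHCO3 induces loss of trimethylamine and gives 12.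

**Further compounds**

F1 | step 9 | S,S′-diethyl (2E,6S,7S,10S,11S,14E)-6,7:10,11-diepoxy-6,11-dimethylhexadeca-2,14-dienebis(thioate) | CCSC(=O)/C=C/CC[C@]1(C)O[C@H]1CC[C@@H]1O[C@@]1(C)CC/C=C/C(=O)SCC
F2 | step 9 | S,S′-diethyl (3R,6S,7S,10S,11S,14R)-6,7:10,11-diepoxy-3,6,11,14-tetramethylhexadecanebis(thioate) | CCSC(=O)C[C@H](C)CC[C@]1(C)O[C@H]1CC[C@@H]1O[C@@]1(C)CC[C@@H](C)CC(=O)SCC
F3 | step 9 | (3R,6S,7S,10S,11S,14R)-6,7:10,11-diepoxy-3,6,11,14-tetramethylhexadecanedial | O=CC[C@H](C)CC[C@]1(C)O[C@H]1CC[C@@H]1O[C@@]1(C)CC[C@@H](C)CC=O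
F4 | step 9 | (3R,6S,7S,10S,11S,14R)-6,7:10,11-diepoxy-3,6,11,14-tetramethyl-2,15-dimethylidenehexadecanedial | O=CC(=C)[C@H](C)CC[C@]1(C)O[C@H]1CC[C@@H]1O[C@@]1(C)CC[C@@H](C)C(=C)C=O
F5 | step 5 | 2,7-dimethylocta-1,7-diene-3,6-diol (stereoisomer mixture) | C=C(C)C(O)CCC(O)C(C)=C
F6 | step 5 | diethyl (4E,8E)-4,9-dimethyldodeca-4,8-dienedioate | CCOC(=O)CC/C(C)=C/CC/C=C(\C)CCC(=O)OCC
F7 | step 5 | diethyl (4S,5S,8S,9S)-4,5:8,9-diepoxy-4,9-dimethyldodecanedioate | CCOC(=O)CC[C@]1(C)O[C@H]1CC[C@@H]1O[C@@]1(C)CCC(=O)OCC
F8 | step 7 | dimethyl (6S,7S,10S,11S)-2,15-bis[(dimethylamino)methyl]-6,7:10,11-diepoxy-3,14-dihydroxy-6,11-dimethylhexadecanedioate (stereoisomer mixture at C2, C3, C14, C15) | COC(=O)C(CN(C)C)C(O)CC[C@]1(C)O[C@H]1CC[C@@H]1O[C@@]1(C)CCC(O)C(CN(C)C)C(=O)OC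
F9 | step 7 | bis(trimethylammonium) diiodide of F8 | COC(=O)C(C[N+](C)(C)C)C(O)CC[C@]1(C)O[C@H]1CC[C@@H]1O[C@@]1(C)CCC(O)C(C[N+](C)(C)C)C(=O)OC.[I-].[I-]
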